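The easy step to read is the last on the card. Starting material passes reversibly over the catalyst to intermediate, intermediate and reagent give target over the catalyst, and target passes to over-reaction product, a first-order loss with neither catalyst nor reagent in its equation.

| setting | west | east | north | south | eta | alpha | gamma | delta |
|---|---|---|---|---|---|---|---|---|
| starting material | 10 mM | 10 mM | 10 mM | 20 mM | 10 mM (fed, over 40 min) | 10 mM | 10 mM | 10 mM (fed, over 40 min) |
| reagent | 12 mM | 12 mM | 12 mM | 12 mM | 12.0 mM | 12.0 mM | 12.0 mM | 12.0 mM |
| catalyst | 0.12 mM | 0.080 mM | 0.18 mM | 0.12 mM | 0.12 mM | 0.12 mM | 0.12 mM | 0.12 mM |
| temperature | 95 °C | 110 °C | 95 °C | 110 °C |  |  | 110 °C | 110 °C |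
| remark | run made earlier | run made earlier | run made earlier | run made earlier | the addition at 90 °C, then warmed to 110 °C; the feed brings no volume worth counting | everything together at the start at 90 °C, warmed to 110 °C at 40 min | everything together at the start | all else is in the flask from the start; the feed brings no volume worth counting |
| time |  |  |  |  | 1.0 h | 1.0 h | 1.0 h | 1.0 h |

- west (time / min: target / %, starting material / %): 15.0: 12, 44; 40.0: 33, 20; 80.0: 40, 8; 120: 38, 6
- east (time / min: target / %, starting material / %): 10.0: 7, 50; 20.0: 20, 31; 25.0: 20, 24; 40.0: 25, 16
- north (time / min: target / %, starting material / %): 10.0: 12, 44; 25.0: 31, 17; 50.0: 47, 12; 80.0: 46, 7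
- south (time / min: target / %, starting material / %): 5.00: 3, 59; 12.0: 14, 29; 25.0: 25, 19; 40.0: 20, 14

(readings scatter by 2 percentage points)

- the numbers in the tables scatter with a standard deviation of 2 percentage points
- reactions considered so far: starting material + catalyst <-> catalyst + intermediate; reagent + catalyst + intermediate -> catalyst + target; target -> over-reaction product

- the best flask by amount of target, in percent of the starting material charged; "all alike" if 1.5 percentage points covers them all (eta / alpha / gamma / delta / all alike)
- amount of target at the end, in percent of the starting material charged, eta
- amount of target at the end, in percent of the starting material charged, alpha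
- amount of target at the end, in percent of the starting material charged, gamma
- amount of target at the end, in percent of the starting material charged, delta

In common logarithms, the fall of target is counted in log units per minute, net of what is still being made. The south run, at 110 °C, gives it from two readings past its peak:

fall = log(25% / 20%) / (40.0 min − 25.0 min) = 0.00646 /min

This hot fall rate, the part of a log unit of target lost per minute past the peak, carries the scatter of those two readings. The west run, at 95 °C, gives 5.57 × 10⁻⁴ /min in the same way, a lower figure, though its two readings differ by no more than the scatter.

The first setting is the temperature of the first 40 min. My own reckoning takes gamma's peak near south's reading at 25.0 min, which leaves 35.0 min of hot fall: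

kept, gamma = 0.594

Alpha is hot for the last 20.0 min, which gives:

kept, alpha = 0.743

So the cold start should favour alpha over gamma.

The second setting is the feed. It makes target later, so delta should stand above gamma. Eta is hot for the same last 20.0 min as alpha, so the same kept fraction applies and by hand it gains nothing over alpha.

The forecast puts alpha first, with alpha 30%, eta 29%, delta 27% and gamma 22%, on the ground that “Hot time therefore destroys target”.

The simulation gives alpha 31.9%, eta 30.1%, delta 27.6% and gamma 23.0%. So alpha is best, by 1.8 percentage points over eta against a margin of 1.5 points, and the forecast stands within its tolerance.

    starting material + catalyst ⇌ catalyst + intermediate (K = 3.10, k = 1100 /M/min, Ea = 65.0 kJ/mol, ΔH = −21.0 kJ/mol)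
    reagent + catalyst + intermediate → catalyst + target (k = 39000 /M²/min, Ea = 48.0 kJ/mol)
    target → over-reaction product (k = 0.0350 /min, Ea = 101 kJ/mol)
    (constants at 110 °C)

Alpha stands 8.9 points above gamma, and delta 4.6 points above gamma. With the loss of target to over-reaction product taken away, that difference between alpha and gamma becomes −15 points, so gamma would lead. Gamma read at 1.5 h is the second flask: the fall rate over the further 30.0 min takes its 23.0% to 14.7%, and the computed flask holds 13.7%.

The numbers in the tables were generated by integration from invented constants.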